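The chroman is read as a rearranged p-quinol ether, and everything rests on the C4–C4a disconnection. In the precursor C4 sits one atom away, on the future C8a, inside a 1-oxaspiro[4.5]deca-6,9-dien-8-one. This spirodienone arises by oxidative dearomatisation of a p-alkylphenol bearing the tertiary alcohol of (R)-linalool. One acid-triggered dienone–phenol 1,2-shift moves C4 to C4a, enlarges the oxolane to the dihydropyran ring, rearomatises the carbocycle and unveils the C6 oxygen. The step exploits the para relation of O1 (on C8a) and the C6 hydroxyl in the benzene ring, and the C8 methyl group, which blocks the second migration terminus. C2 is bought and never touched; the side chain comes by B-alkyl Suzuki coupling.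

Key step: step 3

Remark 1: ring atoms carry chroman numbers (O1, C2–C4, C4a, C5–C8, C8a). The side chain is C1′–C12′ counted from C2. Compound 5 carries 1-oxaspiro[4.5]decane numbers (O1, C2–C4, spiro C5, C6–C10).
Remark 2: commercial (R)-(−)-linalool of high enantiomeric purity is assumed, since it is the only source of C2.
Remark 3: C5 of 5, the carbinol carbon of 18 and C6 of 18 and 19 arise as mixtures and are left open in the SMILES, because these centres are erased later.

Step 1
Reactants: 1 (R)-(−)-linalool; 2 4-bromo-3-methylphenol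
Product: 4 4-[(3R)-3-hydroxy-3,7-dimethyloct-6-en-1-yl]-3-methylphenol, via B-alkyl-9-BBN adduct of linalool 3 (not isolated)
Conditions: 9-BBN dimer (1.2 equiv B–H), THF, 0 °C → rt; then 2, Pd(OAc)2 (3 mol %), SPhos (6 mol %), aq K3PO4, THF, 60 °C
Reagents that add atoms: 9-borabicyclo[3.3.1]nonane (9-BBN), B1C2CCCC1CCC2 (its boron cage stays in 3 only; 4 keeps one hydrogen from it)
Why: Anti-Markovnikov hydroboration, in which 9-BBN takes the monosubstituted vinyl group far faster than the trisubstituted olefin, followed by B-alkyl Suzuki–Miyaura coupling with a catalyst that tolerates the free phenol and the ortho-methyl group, joins C4 to the ring carbon para to the hydroxyl without touching the carbinol centre.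

Step 2
Reactants: 4 4-[(3R)-3-hydroxy-3,7-dimethyloct-6-en-1-yl]-3-methylphenol
Product: 5 (2R)-2,6-dimethyl-2-(4-methylpent-3-en-1-yl)-1-oxaspiro[4.5]deca-6,9-dien-8-one (both C5 epimers)
Conditions: PhI(OAc)2 (1.1 equiv), (CF3)2CHOH, 0 °C
Reagents that add atoms: none
Why: In this hypervalent-iodine oxidative dearomatisation (spiroetherification) the phenoxenium equivalent is captured at its para carbon by the tethered tertiary hydroxyl in a 5-exo mode, faster than by the non-nucleophilic solvent, and the uncontrolled spiro centre is erased in step 3.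

Step 3
Reactants: 5 (2R)-2,6-dimethyl-2-(4-methylpent-3-en-1-yl)-1-oxaspiro[4.5]deca-6,9-dien-8-one
Product: 7 (2R)-2,8-dimethyl-2-(4-methylpent-3-en-1-yl)-6-(triisopropylsilyloxy)chroman, via free chroman-6-ol 6 (not isolated)
Conditions: BF3·OEt2 (0.3 equiv), CH2Cl2, −40 → 0 °C; then 2,6-lutidine, TIPSOTf, 0 °C
Reagents that add atoms: triisopropylsilyl triflate, CC(C)[Si](C(C)C)(C(C)C)OS(=O)(=O)C(F)(F)F
Why: BF3 binds the dienone oxygen of 5 and turns the ring into an oxy-substituted cyclohexadienyl cation with charge on C6 and C10, the two carbons flanking the spiro centre; C4 then shifts with its bonding pair from C5 to C10 (future C8a to future C4a), the charge left on C5 is carried by O1 as an oxocarbenium ion, and loss of the C10 proton gives phenol 6, which is silylated in the same flask. This is the dienone–phenol rearrangement in its p-quinol-ether form (the chemical counterpart of the NIH shift), in which carbon rather than oxygen migrates because only then does the remaining heteroatom stabilise the cation. The dihydropyran ring is closed by this suprafacial 1,2-shift, that is by a one-atom enlargement of the oxolane (5 → 6) through a three-centre transition state and not by an end-to-end cyclisation. No new stereocentre is formed: the spiro centre vanishes on aromatisation, so both epimers of 5 converge, and C2 keeps the linalool configuration because none of its four bonds takes part. The step needs terminus selectivity, which the C6 methyl group secures, since a shift to C6 gives a quaternary carbon that cannot lose a proton and can only revert, whereas the shift to C10–H is made irreversible by aromatisation. Substoichiometric Lewis acid at low temperature is meant to spare the trisubstituted olefin and the tertiary C2–O1 bond.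

Step 4
Reactants: 7 (2R)-2,8-dimethyl-2-(4-methylpent-3-en-1-yl)-6-(triisopropylsilyloxy)chroman; 8 isopropenylboronic acid pinacol ester
Product: 9 (2R)-2,8-dimethyl-2-[(3Z)-4-(4,4,5,5-tetramethyl-1,3,2-dioxaborolan-2-yl)pent-3-en-1-yl]-6-(triisopropylsilyloxy)chroman
Conditions: 8 (4 equiv), Hoveyda–Grubbs II (2 × 5 mol %), CH2Cl2, 40 °C, slow argon purge
Reagents that add atoms: none
Why: In this olefin cross-metathesis the prenyl-type olefin serves as a terminal-alkene surrogate (isobutene leaves), the 1,1-disubstituted boronate does not homodimerise, and the bulky boryl group should end up trans to the chain, as is known for isopropenyl boronate, which fixes the later (E)-geometry of C3′=C4′.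

Step 5
Reactants: 9 (Z)-alkenyl pinacol boronate
Product: 10 (2R)-2-[(3E)-4-iodopent-3-en-1-yl]-2,8-dimethyl-6-(triisopropylsilyloxy)chroman
Conditions: I2, aq NaOH, THF, 0 °C
Reagents that add atoms: iodine, II
Why: Base-mediated iododeboronation of an alkenyl boronate is known to run with retention of the olefin geometry, so boron is exchanged for iodine trans to the chain, and the aryl TIPS ether resists the cold aqueous base.

Step 6
Reactants: 11 (R)-4-benzyl-3-propionyl-1,3-oxazolidin-2-one; 12 allyl iodide
Product: 14 (4R)-4-benzyl-3-[(2S)-2-methylpent-4-enoyl]-1,3-oxazolidin-2-one, via sodium (Z)-enolate 13 (not isolated)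
Conditions: NaHMDS, THF, −78 °C; then 12, −78 → −40 °C
Reagents that add atoms: sodium bis(trimethylsilyl)amide, C[Si](C)(C)[N-][Si](C)(C)C.[Na+] (sodium stays in 13 only)
Why: In this Evans asymmetric alkylation the chelated (Z)-enolate is shielded on one face by the benzyl group, so allyl iodide enters from the other face and sets C8′ as (S).

Step 7
Reactants: 14 (4R)-4-benzyl-3-[(2S)-2-methylpent-4-enoyl]-1,3-oxazolidin-2-one
Product: 15 (2S)-N-methoxy-N,2-dimethylpent-4-enamide
Conditions: MeONHMe·HCl, AlMe3, CH2Cl2, 0 °C → rt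
Reagents that add atoms: N,O-dimethylhydroxylamine hydrochloride, CNOC.Cl
Why: Weinreb aminolysis with the aluminium amide attacks the exocyclic imide carbonyl, frees the auxiliary and does not enolise C8′.

Step 8
Reactants: 15 (2S)-N-methoxy-N,2-dimethylpent-4-enamide; 16 3-methylbut-2-en-1-yl phenyl sulfone (prenyl phenyl sulfone)
Product: 19 (4S)-4,8-dimethyl-6-(phenylsulfonyl)nona-1,7-dien-5-one (both C6 epimers), via lithiated sulfone 17 (not isolated), via tetrahedral lithium adduct 18 (not isolated)
Conditions: 16, n-BuLi, THF, −78 °C; then 15, −78 → −20 °C; AcOH quench at −78 °C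
Reagents that add atoms: n-butyllithium, [Li]CCCC (lithium stays in 17 and 18 only)
Why: In this acylation of an α-sulfonyl carbanion by a Weinreb amide the allylic sulfone anion reacts at its α-carbon, and the chelated tetrahedral adduct prevents over-addition and shields C8′ from enolisation until the acidic quench.

Step 9
Reactants: 19 (4S)-4,8-dimethyl-6-(phenylsulfonyl)nona-1,7-dien-5-one
Product: 20 (4S)-4,8-dimethylnona-1,7-dien-5-one
Conditions: SmI2 (2.2 equiv), THF–MeOH, −78 °C
Reagents that add atoms: none
Why: In this SmI2 reductive desulfonylation of a β-keto sulfone two electrons expel sulfinate, and the samarium dienolate, formed only towards C10′, is protonated kinetically at the α-carbon, which keeps the olefin out of conjugation and C8′ intact.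

Step 10
Reactants: 20 (4S)-4,8-dimethylnona-1,7-dien-5-one
Product: 23 (4S,6R)-6-[(tert-butyldimethylsilyl)oxy]-4,8-dimethylnona-1,7-dien-5-one, via sodium dienolate 21 (not isolated), via sodium alkoxide of the hydroxy ketone 22 (not isolated)
Conditions: NaHMDS (1.1 equiv), THF, −78 °C; (1R)-(−)-(10-camphorsulfonyl)oxaziridine, −78 → −50 °C; then TBSOTf, −78 → −30 °C
Reagents that add atoms: sodium bis(trimethylsilyl)amide, C[Si](C)(C)[N-][Si](C)(C)C.[Na+] (sodium stays in 21 and 22 only); (1R)-(−)-(10-camphorsulfonyl)oxaziridine, CC1(C)[C@H]2CC[C@@]13CS(=O)(=O)N4O[C@]34C2; tert-butyldimethylsilyl triflate, CC(C)(C)[Si](C)(C)OS(=O)(=O)C(F)(F)F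
Why: In this Davis asymmetric enolate hydroxylation the doubly activated C10′ methylene is deprotonated in preference to the hindered C8′–H, the metal dienolate takes up electrophilic oxygen at its α-carbon, the (−)-camphor-derived oxaziridine should give the (R)-carbinol by analogy with its known sense for (Z)-enolates of aryl benzyl ketones, and silylation in the same flask stops α-ketol isomerisation.

Step 11
Reactants: 23 (4S,6R)-6-[(tert-butyldimethylsilyl)oxy]-4,8-dimethylnona-1,7-dien-5-one; 10 (E)-alkenyl iodide
Product: 25 6-O-TIPS-10′-O-TBS bis-silyl ether of the target (2R,8′S,10′R,3′E), via B-alkyl-9-BBN adduct of the ketone 24 (not isolated)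
Conditions: 23, 9-BBN dimer (1.3 equiv B–H), THF, 0 °C → rt; then 10, Pd(dppf)Cl2·CH2Cl2 (5 mol %), AsPh3, aq K3PO4, DMF, rt
Reagents that add atoms: 9-borabicyclo[3.3.1]nonane (9-BBN), B1C2CCCC1CCC2 (its boron cage stays in 24 only; 25 keeps one hydrogen from it)
Why: In this B-alkyl Suzuki–Miyaura coupling 9-BBN takes the terminal olefin faster than the trisubstituted one or the ketone flanked by two branched carbons, and the alkenyl iodide couples with retention, which joins C4′ to C5′ and delivers the (E)-olefin.

Step 12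
Reactants: 25 bis-silyl ether of the target
Product: 26 (4R,6S,10E)-4-hydroxy-13-[(2R)-6-hydroxy-2,8-dimethyl-3,4-dihydro-2H-chromen-2-yl]-2,6,10-trimethyltrideca-2,10-dien-5-one (target, CNP0273237.1)
Conditions: TBAF, AcOH (1:1, 3 equiv each), THF, 0 °C → rt, argon
Reagents that add atoms: none
Why: Fluoride-induced cleavage removes both silyl ethers, and the acetic acid buffer should keep C8′ and C10′ from epimerising and prevent an α-ketol shift.

Compound list
1 | (R)-(−)-linalool | CC(C)=CCC[C@@](C)(O)C=C | starting material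
2 | 4-bromo-3-methylphenol | Cc1cc(O)ccc1Br | starting material
3 | B-alkyl-9-BBN adduct of linalool, boron on the former vinyl CH2, carbinol centre unchanged (not isolated) | CC(C)=CCC[C@@](C)(O)CCB1C2CCCC1CCC2 | intermediate
4 | 4-[(3R)-3-hydroxy-3,7-dimethyloct-6-en-1-yl]-3-methylphenol | CC(C)=CCC[C@@](C)(O)CCc1ccc(O)cc1C | intermediate
5 | (2R)-2,6-dimethyl-2-(4-methylpent-3-en-1-yl)-1-oxaspiro[4.5]deca-6,9-dien-8-one, both C5 epimers | CC(C)=CCC[C@]1(C)CCC2(O1)C=CC(=O)C=C2C | intermediate
6 | (2R)-2,8-dimethyl-2-(4-methylpent-3-en-1-yl)chroman-6-ol (not isolated) | CC(C)=CCC[C@]1(C)CCc2cc(O)cc(C)c2O1 | intermediate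
7 | (2R)-2,8-dimethyl-2-(4-methylpent-3-en-1-yl)-6-(triisopropylsilyloxy)chroman | CC(C)=CCC[C@]1(C)CCc2cc(O[Si](C(C)C)(C(C)C)C(C)C)cc(C)c2O1 | intermediate
8 | isopropenylboronic acid pinacol ester | CC(=C)B1OC(C)(C)C(C)(C)O1 | starting material
9 | (2R)-2,8-dimethyl-2-[(3Z)-4-(pinacolboryl)pent-3-en-1-yl]-6-(triisopropylsilyloxy)chroman | CC1(C)OB(OC1(C)C)/C(C)=C/CC[C@]1(C)CCc2cc(O[Si](C(C)C)(C(C)C)C(C)C)cc(C)c2O1 | intermediate
10 | (2R)-2-[(3E)-4-iodopent-3-en-1-yl]-2,8-dimethyl-6-(triisopropylsilyloxy)chroman | I/C(C)=C/CC[C@]1(C)CCc2cc(O[Si](C(C)C)(C(C)C)C(C)C)cc(C)c2O1 | intermediate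
11 | (R)-4-benzyl-3-propionyl-1,3-oxazolidin-2-one | CCC(=O)N1[C@H](Cc2ccccc2)COC1=O | starting material
12 | allyl iodide | C=CCI | starting material
13 | sodium (Z)-enolate of 11 (not isolated) | C/C=C(\[O-])N1[C@H](Cc2ccccc2)COC1=O.[Na+] | intermediate
14 | (4R)-4-benzyl-3-[(2S)-2-methylpent-4-enoyl]-1,3-oxazolidin-2-one | C=CC[C@H](C)C(=O)N1[C@H](Cc2ccccc2)COC1=O | intermediate
15 | (2S)-N-methoxy-N,2-dimethylpent-4-enamide | C=CC[C@H](C)C(=O)N(C)OC | intermediate
16 | 3-methylbut-2-en-1-yl phenyl sulfone | CC(C)=CCS(=O)(=O)c1ccccc1 | starting material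
17 | α-lithiated prenyl phenyl sulfone (not isolated) | [Li]C(C=C(C)C)S(=O)(=O)c1ccccc1 | intermediate
18 | tetrahedral lithium adduct of 17 and 15 (not isolated) | C=CC[C@H](C)C([O-])(N(C)OC)C(C=C(C)C)S(=O)(=O)c1ccccc1.[Li+] | intermediate
19 | (4S)-4,8-dimethyl-6-(phenylsulfonyl)nona-1,7-dien-5-one, both C6 epimers | C=CC[C@H](C)C(=O)C(C=C(C)C)S(=O)(=O)c1ccccc1 | intermediate
20 | (4S)-4,8-dimethylnona-1,7-dien-5-one | C=CC[C@H](C)C(=O)CC=C(C)C | intermediate
21 | sodium (Z)-dienolate of 20 (not isolated) | C=CC[C@H](C)C(/[O-])=C/C=C(C)C.[Na+] | intermediate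
22 | sodium alkoxide of (4S,6R)-6-hydroxy-4,8-dimethylnona-1,7-dien-5-one (not isolated) | C=CC[C@H](C)C(=O)[C@H]([O-])C=C(C)C.[Na+] | intermediate
23 | (4S,6R)-6-[(tert-butyldimethylsilyl)oxy]-4,8-dimethylnona-1,7-dien-5-one | C=CC[C@H](C)C(=O)[C@H](O[Si](C)(C)C(C)(C)C)C=C(C)C | intermediate
24 | B-alkyl-9-BBN adduct of 23, boron on C5′ (not isolated) | CC(C)=C[C@@H](O[Si](C)(C)C(C)(C)C)C(=O)[C@@H](C)CCCB1C2CCCC1CCC2 | intermediate
25 | 6-O-TIPS-10′-O-TBS bis-silyl ether of the target | CC(C)=C[C@@H](O[Si](C)(C)C(C)(C)C)C(=O)[C@@H](C)CCC/C(C)=C/CC[C@]1(C)CCc2cc(O[Si](C(C)C)(C(C)C)C(C)C)cc(C)c2O1 | intermediate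
26 | (4R,6S,10E)-4-hydroxy-13-[(2R)-6-hydroxy-2,8-dimethyl-3,4-dihydro-2H-chromen-2-yl]-2,6,10-trimethyltrideca-2,10-dien-5-one | CC(C)=C[C@@H](O)C(=O)[C@@H](C)CCC/C(C)=C/CC[C@]1(C)CCc2cc(O)cc(C)c2O1 | target

Total step count: 12.
Longest linear sequence: 7 steps (1–5, 11, 12). The branch 6–10, 11, 12 is equally long.

Steps most likely to fail

Step 3 (key step).
- **What may go wrong:** the shift of a primary alkyl group may be too slow under substoichiometric Lewis acid. Stronger acid would bring protonation of the side-chain olefin, or ionisation of the tertiary C2–O1 bond with loss of configuration.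
- **Fallback, from 5 back to 6:** the same C4 shift is run at the dienol oxidation level, where the cation forms far more easily. Luche reduction of 5 (NaBH4, CeCl3·7H2O, MeOH, −40 °C) should give the spirodienol F1. A trace of weak acid (PPTS, CH2Cl2, 0 °C) ionises the bis-allylic alcohol, and the dienol–benzene rearrangement closes the same C4–C4a bond to give the 6-deoxychroman F2. Iridium-catalysed C–H borylation ([Ir(OMe)(cod)]2, dtbpy, B2pin2, THF, 60 °C) reaches only the position without an ortho neighbour in a 1,2,3-trisubstituted benzene (C6) and gives the aryl boronate F3. NaBO3·4H2O (THF–H2O) oxidises it to 6, which is silylated as in step 3.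

Step 4.
- **What may go wrong:** slow turnover between two hindered olefins with catalyst decay, self-metathesis of 7, or incomplete control of the olefin geometry.
- **Fallback, from 7 back to 10 (9 is bypassed):** the C4′ unit is built by alkyne chemistry. Ozonolysis of 7 (O3, CH2Cl2–MeOH, −78 °C, dye end-point; Me2S) gives the aldehyde F4. Ramirez olefination (CBr4, PPh3, CH2Cl2, 0 °C) gives the dibromoolefin F5. n-BuLi followed by MeI (Corey–Fuchs sequence, THF, −78 °C → rt) gives the methylalkyne F6. One-flask hydrozirconation with excess Schwartz reagent (THF, 40 °C, equilibration of zirconium to the less hindered, methyl-side carbon) and iodinolysis lead to 10.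

Step 10.
- **What may go wrong:** poor facial selectivity of the external chiral oxidant on an acyclic dienolate, partial attack at the γ-carbon, or proton exchange that erodes C8′.
- **Fallback, from 20 back to 23:** control is moved from the reagent to a covalently bound auxiliary (SAMP-hydrazone method). SAMP is chosen by analogy with the known sense of its alkylations. Condensation of 20 with SAMP (cyclohexane, 60 °C) gives the hydrazone F7. LDA (THF, −78 °C) metalates the C10′ side, and achiral 2-(phenylsulfonyl)-3-phenyloxaziridine delivers oxygen to the face left open by the methoxymethylpyrrolidine, giving the hydroxy hydrazone F8. Mild hydrolysis (saturated aqueous oxalic acid, Et2O) frees the hydroxy ketone F9, and TBSOTf/2,6-lutidine leads to 23.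

Further compounds
F1 | step 3 | (2R)-2,6-dimethyl-2-(4-methylpent-3-en-1-yl)-1-oxaspiro[4.5]deca-6,9-dien-8-ol (C5 and C8 open) | CC(C)=CCC[C@]1(C)CCC2(O1)C=CC(O)C=C2C
F2 | step 3 | (2R)-2,8-dimethyl-2-(4-methylpent-3-en-1-yl)chroman | CC(C)=CCC[C@]1(C)CCc2cccc(C)c2O1
F3 | step 3 | (2R)-2,8-dimethyl-2-(4-methylpent-3-en-1-yl)-6-(4,4,5,5-tetramethyl-1,3,2-dioxaborolan-2-yl)chroman | CC(C)=CCC[C@]1(C)CCc2cc(B3OC(C)(C)C(C)(C)O3)cc(C)c2O1
F4 | step 4 | 3-[(2S)-2,8-dimethyl-6-(triisopropylsilyloxy)chroman-2-yl]propanal (descriptor changes by priority only) | O=CCC[C@]1(C)CCc2cc(O[Si](C(C)C)(C(C)C)C(C)C)cc(C)c2O1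
F5 | step 4 | (2R)-2-(4,4-dibromobut-3-en-1-yl)-2,8-dimethyl-6-(triisopropylsilyloxy)chroman | BrC(Br)=CCC[C@]1(C)CCc2cc(O[Si](C(C)C)(C(C)C)C(C)C)cc(C)c2O1
F6 | step 4 | (2R)-2,8-dimethyl-2-(pent-3-yn-1-yl)-6-(triisopropylsilyloxy)chroman | CC#CCC[C@]1(C)CCc2cc(O[Si](C(C)C)(C(C)C)C(C)C)cc(C)c2O1
F7 | step 10 | SAMP hydrazone of (4S)-4,8-dimethylnona-1,7-dien-5-one | C=CC[C@H](C)C(CC=C(C)C)=NN1CCC[C@H]1COC
F8 | step 10 | SAMP hydrazone of (4S,6R)-6-hydroxy-4,8-dimethylnona-1,7-dien-5-one | C=CC[C@H](C)C(=NN1CCC[C@H]1COC)[C@H](O)C=C(C)C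
F9 | step 10 | (4S,6R)-6-hydroxy-4,8-dimethylnona-1,7-dien-5-one | C=CC[C@H](C)C(=O)[C@H](O)C=C(C)C
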